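**Plan**

- Retrosynthesis: cut first the two C(=O)–C(alpha) bonds of the 2-methylbutanoyl groups on C8 and C8' (ketone read as carbinol, ethyl as vinyl), then the two C8–CHO bonds (back to aryl bromides), then the two C6–CH bridge bonds to 6-methylheptanal, and last the C4–C4a and O1–C2 bonds of each pyran ring (phloroglucinol + isoprene).
- Forward: the pyran ring is fused onto phloroglucinol; the chroman is benzylated and brominated at C8; two units are joined at C6 through the aldehyde carbon; both bromines become formyl groups; double crotylation, alkene reduction, oxidation and debenzylation finish the side chains.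
- Enabling feature: the only stereocentres are the two exocyclic alpha carbons next to the aryl ketone carbonyls on C8 and C8' of the two chroman benzene rings, each carrying CH3 and C2H5. With vinyl for ethyl and CH–OH for C=O, each is an anti crotyl adduct of an aryl aldehyde.
- Stereochemistry: both alpha centres are set (R) in one operation by (R)-TRIP-catalysed addition of (E)-crotyl pinacol boronate (E-alkene gives anti, catalyst picks the Re face); the carbinol centres formed alongside are oxidised away later.

Key step: step 6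

Remark: (R)-TRIP is assumed to send the crotyl group to the Re face of this aryl aldehyde, as it does for simple benzaldehydes; Re-face anti addition corresponds to the (1R,2R) adduct needed.
Remark: 6-methylheptanal is taken as a catalogue aldehyde.

**Step 1**
Reactants: 1 phloroglucinol; 2 isoprene
Product: 3 5,7-dihydroxy-2,2-dimethylchroman
Conditions: 2 (0.8 equiv, slow addition), Amberlyst 15, THF/heptane, 65 °C
Reagents that add atoms: none
Why: Acid-catalysed Friedel–Crafts prenylation of the symmetric triphenol followed by Markovnikov addition of the ortho hydroxyl to the prenyl double bond (one-pot chromanylation of a phenol by isoprene) should give the single possible monochroman, and sub-stoichiometric isoprene limits a second annulation.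

**Step 2**
Reactants: 3 5,7-dihydroxy-2,2-dimethylchroman
Product: 4 5,7-bis(benzyloxy)-2,2-dimethylchroman
Conditions: BnBr (2.3 equiv), K2CO3, DMF, 0 °C → rt
Reagents that add atoms: benzyl bromide, BrCc1ccccc1
Why: Williamson etherification of both phenols with K2CO3 in a dipolar aprotic solvent favours O- over C-alkylation, as in the benzylation of 5,7-dihydroxyflavans.

**Step 3**
Reactants: 4 5,7-bis(benzyloxy)-2,2-dimethylchroman
Product: 5 5,7-bis(benzyloxy)-8-bromo-2,2-dimethylchroman
Conditions: NBS (1.0 equiv), CH2Cl2, −78 → 0 °C, dark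
Reagents that add atoms: N-bromosuccinimide, O=C1CCC(=O)N1Br
Why: Electrophilic aromatic bromination should take C8, which lies between the tied-back ring oxygen and one benzyloxy group, in preference to C6 between two freely rotating benzyloxy groups, the same steric preference that 5,7-di-O-benzyl flavans show toward NBS.

**Step 4**
Reactants: 5 5,7-bis(benzyloxy)-8-bromo-2,2-dimethylchroman (2.1 equiv); 6 6-methylheptanal
Product: 8 1,1-bis[5,7-bis(benzyloxy)-8-bromo-2,2-dimethylchroman-6-yl]-6-methylheptane, via benzylic carbinol 7 (not isolated)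
Conditions: Sc(OTf)3 (10 mol%), CH2Cl2/MeCN, rt
Reagents that add atoms: none
Why: Twofold Friedel–Crafts hydroxyalkylation–alkylation (diarylmethane condensation of an electron-rich arene with an aldehyde): with C8 blocked by bromine, the only free ring carbon C6 attacks the activated aldehyde, the o,o'-dialkoxybenzylic carbinol 7 ionises readily and a second molecule of 5 captures the cation; the bridging carbon carries two identical aryl groups and is no stereocentre.

**Step 5**
Reactants: 8 1,1-bis[5,7-bis(benzyloxy)-8-bromo-2,2-dimethylchroman-6-yl]-6-methylheptane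
Product: 11 6,6'-(6-methylheptane-1,1-diyl)bis[5,7-bis(benzyloxy)-2,2-dimethylchroman-8-carbaldehyde], via 8,8'-dilithio species 9 (not isolated), via bis(lithium aminoalkoxide) 10 (not isolated)
Conditions: n-BuLi (2.3 equiv), THF, −78 °C; DMF (6 equiv), −78 → 0 °C; H2O
Reagents that add atoms: N,N-dimethylformamide, CN(C)C=O
Why: Bromine–lithium exchange at both C8 positions is faster at −78 °C than any attack on the benzyl ethers, and the chelation-stabilised aryllithiums add to DMF to give aminoalkoxides that release the aldehydes on hydrolysis (Bouveault formylation).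

**Step 6**
Reactants: 11 6,6'-(6-methylheptane-1,1-diyl)bis[5,7-bis(benzyloxy)-2,2-dimethylchroman-8-carbaldehyde]; 12 (E)-crotylboronic acid pinacol ester (3 equiv)
Product: 14 1,1-bis{5,7-bis(benzyloxy)-8-[(1R,2R)-1-hydroxy-2-methylbut-3-enyl]-2,2-dimethylchroman-6-yl}-6-methylheptane, via bis(pinacol borate) ester 13 (not isolated)
Conditions: (R)-TRIP [(R)-3,3'-bis(2,4,6-triisopropylphenyl)-1,1'-binaphthyl-2,2'-diyl hydrogen phosphate] (10 mol%), 4 Å MS, toluene, −30 → 0 °C; Et3N, then aq NaHCO3
Reagents that add atoms: none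
Why: The phosphoric acid hydrogen-bonds to a pinacol oxygen of the boronate while its phosphoryl oxygen holds the formyl C–H, so each aldehyde is crotylated through a closed six-membered chair transition state in which boron binds the carbonyl oxygen and the gamma carbon of the crotyl group bonds to the carbonyl carbon; the closest known reaction is the chiral phosphoric acid-catalysed allyl- and crotylboration of aromatic aldehydes with pinacol boronates. No ring is closed, the cyclic array being only a transition state. At each arm the methyl-bearing carbon is fixed anti to the carbinol by the E-alkene (methyl equatorial in the chair) and its absolute (R) configuration by the catalyst's choice of the aldehyde Re face, which also sets the carbinol carbon (R); that carbinol centre is erased in step 8. The step needs Re-face, anti addition at both formyl groups: the two aldehydes lie on different rings far apart and should react independently under catalyst control, and benzyl protection removes the phenol hydrogen bonds that would deactivate the aldehydes and compete for the catalyst. Because two independent additions build two identical arms, a single facial error should end in a diastereomer with one (R) and one (S) arm that chromatography can remove, so the doubly (R) material should be enriched beyond the selectivity of one event. The borate 13 is cleaved on mild basic work-up, and the acid-labile trialkoxybenzylic carbinols are kept from acid by the Et3N quench and base-washed silica.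

**Step 7**
Reactants: 14 1,1-bis{5,7-bis(benzyloxy)-8-[(1R,2R)-1-hydroxy-2-methylbut-3-enyl]-2,2-dimethylchroman-6-yl}-6-methylheptane
Product: 15 1,1-bis{5,7-bis(benzyloxy)-8-[(1R,2R)-1-hydroxy-2-methylbutyl]-2,2-dimethylchroman-6-yl}-6-methylheptane
Conditions: 2-nitrobenzenesulfonylhydrazide (NBSH, 6 equiv), Et3N, CH2Cl2, rt
Reagents that add atoms: none
Why: Diimide generated from the sulfonylhydrazide transfers two hydrogens suprafacially to the unhindered terminal alkenes without a metal, so no double-bond migration can scramble the allylic methyl-bearing centre and neither the benzyl ethers nor the benzylic C–O bonds are touched.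

**Step 8**
Reactants: 15 1,1-bis{5,7-bis(benzyloxy)-8-[(1R,2R)-1-hydroxy-2-methylbutyl]-2,2-dimethylchroman-6-yl}-6-methylheptane
Product: 16 1,1-bis{5,7-bis(benzyloxy)-2,2-dimethyl-8-[(2R)-2-methylbutanoyl]chroman-6-yl}-6-methylheptane
Conditions: Dess–Martin periodinane (3 equiv), pyridine, CH2Cl2, 0 °C → rt
Reagents that add atoms: none
Why: Dess–Martin oxidation under pyridine buffering should convert the hindered secondary benzylic alcohols to the aryl ketones without acid or base strong enough to ionise the carbinol or enolise the new ketone, so the alpha centres stay (R) while the carbinol centres are erased.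

**Step 9**
Reactants: 16 1,1-bis{5,7-bis(benzyloxy)-2,2-dimethyl-8-[(2R)-2-methylbutanoyl]chroman-6-yl}-6-methylheptane
Product: 17 1,1-bis{5,7-dihydroxy-2,2-dimethyl-8-[(2R)-2-methylbutanoyl]chroman-6-yl}-6-methylheptane (CNP0324275.1)
Conditions: H2 (1 atm), Pd/C (10 wt%), EtOAc, rt
Reagents that add atoms: none
Why: Catalytic hydrogenolysis of the four aryl benzyl ethers under neutral conditions should free the phenols, whose hydrogen bonds to the ketone carbonyls make the 2-hydroxyaryl ketones resistant to further reduction and leave the alpha centres unchanged.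

**Compound list**

1 | phloroglucinol | Oc1cc(O)cc(O)c1 | starting material
2 | isoprene | C=CC(C)=C | starting material
3 | 5,7-dihydroxy-2,2-dimethylchroman | CC1(C)CCc2c(O)cc(O)cc2O1 | intermediate
4 | 5,7-bis(benzyloxy)-2,2-dimethylchroman | CC1(C)CCc2c(OCc3ccccc3)cc(OCc3ccccc3)cc2O1 | intermediate
5 | 5,7-bis(benzyloxy)-8-bromo-2,2-dimethylchroman | CC1(C)CCc2c(OCc3ccccc3)cc(OCc3ccccc3)c(Br)c2O1 | intermediate
6 | 6-methylheptanal | CC(C)CCCCC=O | starting material
7 | 1-[5,7-bis(benzyloxy)-8-bromo-2,2-dimethylchroman-6-yl]-6-methylheptan-1-ol (not isolated) | CC(C)CCCCC(O)c1c(OCc2ccccc2)c(Br)c2OC(C)(C)CCc2c1OCc1ccccc1 | intermediate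
8 | 1,1-bis[5,7-bis(benzyloxy)-8-bromo-2,2-dimethylchroman-6-yl]-6-methylheptane | CC(C)CCCCC(c1c(OCc2ccccc2)c(Br)c2OC(C)(C)CCc2c1OCc1ccccc1)c1c(OCc2ccccc2)c(Br)c2OC(C)(C)CCc2c1OCc1ccccc1 | intermediate
9 | 8,8'-dilithio derivative of 8 (not isolated) | CC(C)CCCCC(c1c(OCc2ccccc2)c([Li])c2OC(C)(C)CCc2c1OCc1ccccc1)c1c(OCc2ccccc2)c([Li])c2OC(C)(C)CCc2c1OCc1ccccc1 | intermediate
10 | bis(lithium alpha-dimethylaminoalkoxide) from 9 and DMF (not isolated) | CC(C)CCCCC(c1c(OCc2ccccc2)c(C(O[Li])N(C)C)c2OC(C)(C)CCc2c1OCc1ccccc1)c1c(OCc2ccccc2)c(C(O[Li])N(C)C)c2OC(C)(C)CCc2c1OCc1ccccc1 | intermediate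
11 | 6,6'-(6-methylheptane-1,1-diyl)bis[5,7-bis(benzyloxy)-2,2-dimethylchroman-8-carbaldehyde] | CC(C)CCCCC(c1c(OCc2ccccc2)c(C=O)c2OC(C)(C)CCc2c1OCc1ccccc1)c1c(OCc2ccccc2)c(C=O)c2OC(C)(C)CCc2c1OCc1ccccc1 | intermediate
12 | (E)-crotylboronic acid pinacol ester | C/C=C/CB1OC(C)(C)C(C)(C)O1 | starting material
13 | bis(pinacol borate) ester of 14 (not isolated) | CC(C)CCCCC(c1c(OCc2ccccc2)c([C@H](OB2OC(C)(C)C(C)(C)O2)[C@H](C)C=C)c2OC(C)(C)CCc2c1OCc1ccccc1)c1c(OCc2ccccc2)c([C@H](OB2OC(C)(C)C(C)(C)O2)[C@H](C)C=C)c2OC(C)(C)CCc2c1OCc1ccccc1 | intermediate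
14 | 1,1-bis{5,7-bis(benzyloxy)-8-[(1R,2R)-1-hydroxy-2-methylbut-3-enyl]-2,2-dimethylchroman-6-yl}-6-methylheptane | CC(C)CCCCC(c1c(OCc2ccccc2)c([C@H](O)[C@H](C)C=C)c2OC(C)(C)CCc2c1OCc1ccccc1)c1c(OCc2ccccc2)c([C@H](O)[C@H](C)C=C)c2OC(C)(C)CCc2c1OCc1ccccc1 | intermediate
15 | 1,1-bis{5,7-bis(benzyloxy)-8-[(1R,2R)-1-hydroxy-2-methylbutyl]-2,2-dimethylchroman-6-yl}-6-methylheptane | CC(C)CCCCC(c1c(OCc2ccccc2)c([C@H](O)[C@H](C)CC)c2OC(C)(C)CCc2c1OCc1ccccc1)c1c(OCc2ccccc2)c([C@H](O)[C@H](C)CC)c2OC(C)(C)CCc2c1OCc1ccccc1 | intermediate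
16 | 1,1-bis{5,7-bis(benzyloxy)-2,2-dimethyl-8-[(2R)-2-methylbutanoyl]chroman-6-yl}-6-methylheptane | CC(C)CCCCC(c1c(OCc2ccccc2)c(C(=O)[C@H](C)CC)c2OC(C)(C)CCc2c1OCc1ccccc1)c1c(OCc2ccccc2)c(C(=O)[C@H](C)CC)c2OC(C)(C)CCc2c1OCc1ccccc1 | intermediate
17 | 1,1-bis{5,7-dihydroxy-2,2-dimethyl-8-[(2R)-2-methylbutanoyl]chroman-6-yl}-6-methylheptane (CNP0324275.1) | CC[C@@H](C)C(=O)c1c(O)c(C(CCCCC(C)C)c2c(O)c3c(c(C(=O)[C@H](C)CC)c2O)OC(C)(C)CC3)c(O)c2c1OC(C)(C)CC2 | target

**Step count and risks**

Total step count: 9. Longest linear sequence: 9 steps (1 → 17).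

Steps most likely to fail:

1. Step 6 (key step). The formyl groups sit between a benzyloxy group and the ring oxygen, so binding in the catalyst pocket may be slow or poorly face-selective. The acid may also ionise the trialkoxybenzylic borates, and elimination toward a diene would erode the alpha centres. Fallback, stoichiometric reagent control under basic conditions instead of Brønsted acid catalysis: starting from 11, (E)-but-2-enyldiisopinocampheylborane F1 is prepared in the flask at −78 °C from trans-2-butene, n-BuLi/KOt-Bu, (+)-B-methoxydiisopinocampheylborane (the antipode expected to attack the Re face) and BF3·OEt2. It is expected to add to both aldehydes in THF at −78 °C through the same chair arrangement to give the bis(diisopinocampheylborinate) of the diol F2. NaOH/H2O2 then releases diol 14, where the route continues.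

2. Step 4. The second arylation may stall at the carbinol or its dehydration product because C6 is flanked by two benzyloxy groups, and the Lewis acid may cause benzyl transfer or loss of bromine. Fallback, bridging with free phenols before protection: from 5, n-BuLi in THF at −78 °C gives 5,7-bis(benzyloxy)-2,2-dimethylchroman-8-yllithium F3. DMF converts it to the lithium aminoalkoxide F4 and water to 5,7-bis(benzyloxy)-2,2-dimethylchroman-8-carbaldehyde F5. BCl3/pentamethylbenzene (CH2Cl2, −78 °C) removes both benzyl groups to give 5,7-dihydroxy-2,2-dimethylchroman-8-carbaldehyde F6. Its C6, now between two free hydroxyls and the only open ring position, should condense with 6 under piperidinium acetate catalysis in MeOH through 6-(1-hydroxy-6-methylheptyl)-5,7-dihydroxy-2,2-dimethylchroman-8-carbaldehyde F7 to the bridged tetraphenol dialdehyde F8. BnBr/K2CO3 in DMF then gives 11, so steps 4 and 5 are bypassed.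

3. Step 9. Hydrogenolysis may be slow at the crowded ethers beside the bridge, and forcing it risks reduction of the aryl ketones. Fallback, Lewis acid dealkylation instead of hydrogenolysis: from 16, BCl3 with pentamethylbenzene as benzyl cation trap in CH2Cl2 at −78 °C should cleave the four aryl benzyl ethers without hydrogen and give 17 directly; no new compound lies on the way.

**Further compounds**

F1 | step 6 | (E)-but-2-enyldiisopinocampheylborane from (+)-B-methoxydiisopinocampheylborane | C/C=C/CB([C@H]1C[C@H]2C[C@@H]([C@@H]1C)C2(C)C)[C@H]1C[C@H]2C[C@@H]([C@@H]1C)C2(C)C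
F2 | step 6 | bis(diisopinocampheylborinate) of diol 14 | CC(C)CCCCC(c1c(OCc2ccccc2)c([C@H](OB([C@H]3C[C@H]4C[C@@H]([C@@H]3C)C4(C)C)[C@H]3C[C@H]4C[C@@H]([C@@H]3C)C4(C)C)[C@H](C)C=C)c2OC(C)(C)CCc2c1OCc1ccccc1)c1c(OCc2ccccc2)c([C@H](OB([C@H]3C[C@H]4C[C@@H]([C@@H]3C)C4(C)C)[C@H]3C[C@H]4C[C@@H]([C@@H]3C)C4(C)C)[C@H](C)C=C)c2OC(C)(C)CCc2c1OCc1ccccc1
F3 | step 4 | 5,7-bis(benzyloxy)-2,2-dimethylchroman-8-yllithium | CC1(C)CCc2c(OCc3ccccc3)cc(OCc3ccccc3)c([Li])c2O1
F4 | step 4 | lithium [5,7-bis(benzyloxy)-2,2-dimethylchroman-8-yl](dimethylamino)methoxide | CC1(C)CCc2c(OCc3ccccc3)cc(OCc3ccccc3)c(C(O[Li])N(C)C)c2O1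
F5 | step 4 | 5,7-bis(benzyloxy)-2,2-dimethylchroman-8-carbaldehyde | CC1(C)CCc2c(OCc3ccccc3)cc(OCc3ccccc3)c(C=O)c2O1
F6 | step 4 | 5,7-dihydroxy-2,2-dimethylchroman-8-carbaldehyde | CC1(C)CCc2c(O)cc(O)c(C=O)c2O1
F7 | step 4 | 6-(1-hydroxy-6-methylheptyl)-5,7-dihydroxy-2,2-dimethylchroman-8-carbaldehyde | CC(C)CCCCC(O)c1c(O)c(C=O)c2OC(C)(C)CCc2c1O
F8 | step 4 | 6,6'-(6-methylheptane-1,1-diyl)bis(5,7-dihydroxy-2,2-dimethylchroman-8-carbaldehyde) | CC(C)CCCCC(c1c(O)c(C=O)c2OC(C)(C)CCc2c1O)c1c(O)c(C=O)c2OC(C)(C)CCc2c1O
F0 | step 9 | none | none
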